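**Retrosynthetic overview**
1. The target is the threo (7R,8R) isomer, i.e. (2R,3R) in propyl acetate numbering. It is reached by desilylation at C7–O after acetylation of the only free (primary, C9) hydroxyl, which comes from reductive removal of an Evans auxiliary.
2. Key C7–C8 bond: intermolecular Evans syn aldol between the Z-boron enolate of an N-(aryloxyacetyl)oxazolidinone and 3,4,5-trimethoxybenzaldehyde. It sets both stereocentres.
3. The imide comes from the aryloxyacetic acid and (S)-4-benzyloxazolidin-2-one. The acid comes from 4-allyl-2,6-dimethoxyphenol and ethyl bromoacetate (Williamson ether synthesis, C8–O–C4' bond made first).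
4. No ring is formed: both benzene rings and the auxiliary ring are bought, and the auxiliary is recovered.

Assumption: species that differ from a listed compound only as a salt or metal alkoxide destroyed in aqueous work-up (e.g. the lithium carboxylate in step 2) are not numbered separately.

**Route**

Step 1
Reactants: 1 4-allyl-2,6-dimethoxyphenol (methoxyeugenol); 2 ethyl bromoacetate
Product: 3 ethyl 2-(4-allyl-2,6-dimethoxyphenoxy)acetate
Conditions: K2CO3 (2 equiv), acetone, reflux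
Reagents that add atoms: none
Why: Williamson ether synthesis, in which the phenoxide formed by K2CO3 displaces bromide from the activated α-bromo ester (SN2) and the mild base leaves the allyl group unisomerised.

Step 2
Reactants: 3 ethyl 2-(4-allyl-2,6-dimethoxyphenoxy)acetate
Product: 4 2-(4-allyl-2,6-dimethoxyphenoxy)acetic acid
Conditions: LiOH·H2O (2 equiv), THF/H2O 3:1, rt; then 1 M HCl to pH 2
Reagents that add atoms: lithium hydroxide, [Li+].[OH-]
Why: Ester saponification (acyl substitution by hydroxide) is driven to completion by carboxylate formation and does not touch the aryl ether or the allyl group at room temperature.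

Step 3
Reactants: 4 2-(4-allyl-2,6-dimethoxyphenoxy)acetic acid; 5 (S)-4-benzyloxazolidin-2-one
Product: 7 (S)-4-benzyl-3-[2-(4-allyl-2,6-dimethoxyphenoxy)acetyl]oxazolidin-2-one, via pivalic mixed anhydride 6 (not isolated)
Conditions: PivCl (1.1 equiv), Et3N (2.5 equiv), THF, −20 °C; then 5, LiCl (1.1 equiv), −20 °C to rt
Reagents that add atoms: none
Why: N-acylation of the oxazolidinone through a mixed pivalic anhydride, where the LiCl-activated oxazolidinone attacks the unhindered aryloxyacetyl carbonyl rather than the tert-butyl-shielded one.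

Step 4
Reactants: 7 (S)-4-benzyl-3-[2-(4-allyl-2,6-dimethoxyphenoxy)acetyl]oxazolidin-2-one; 8 3,4,5-trimethoxybenzaldehyde
Product: 11 (S)-4-benzyl-3-[(2S,3R)-2-(4-allyl-2,6-dimethoxyphenoxy)-3-hydroxy-3-(3,4,5-trimethoxyphenyl)propanoyl]oxazolidin-2-one, via Z-dibutylboron enolate 9 (not isolated), via dibutylboron aldolate 10 (not isolated)
Conditions: Bu2BOTf (1.2 equiv), Et3N (1.4 equiv), CH2Cl2, −78 to 0 °C; then 8 (1.1 equiv), −78 to 0 °C; then pH 7 phosphate buffer, MeOH, 30% H2O2, 0 °C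
Reagents that add atoms: none
Why: Evans syn aldol, in which the Z-boron enolate reacts through a closed Zimmerman–Traxler chair with the ring carbonyl turned away from the enolate oxygen, so the aldehyde adds to the enolate face opposite the benzyl group and gives the syn (2S,3R) adduct that corresponds to the threo (7R,8R) target.

Step 5
Reactants: 11 (S)-4-benzyl-3-[(2S,3R)-2-(4-allyl-2,6-dimethoxyphenoxy)-3-hydroxy-3-(3,4,5-trimethoxyphenyl)propanoyl]oxazolidin-2-one
Product: 12 (S)-4-benzyl-3-[(2S,3R)-2-(4-allyl-2,6-dimethoxyphenoxy)-3-(tert-butyldimethylsilyloxy)-3-(3,4,5-trimethoxyphenyl)propanoyl]oxazolidin-2-one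
Conditions: TBSOTf (1.5 equiv), 2,6-lutidine (2.5 equiv), CH2Cl2, −78 to 0 °C
Reagents that add atoms: tert-butyldimethylsilyl trifluoromethanesulfonate, CC(C)(C)[Si](C)(C)OS(=O)(=O)C(F)(F)F
Why: Silyl ether formation with the highly electrophilic silyl triflate and a hindered pyridine base caps the benzylic hydroxyl at low temperature without retro-aldol or epimerisation, so C7–OH is masked before C9–OH is unveiled.

Step 6
Reactants: 12 (S)-4-benzyl-3-[(2S,3R)-2-(4-allyl-2,6-dimethoxyphenoxy)-3-(tert-butyldimethylsilyloxy)-3-(3,4,5-trimethoxyphenyl)propanoyl]oxazolidin-2-one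
Product: 13 (2R,3R)-2-(4-allyl-2,6-dimethoxyphenoxy)-3-(tert-butyldimethylsilyloxy)-3-(3,4,5-trimethoxyphenyl)propan-1-ol
Conditions: LiBH4 (2 equiv), MeOH (2 equiv), THF, 0 °C; then H2O
Reagents that add atoms: none
Why: Reductive cleavage of the Evans auxiliary, in which methanol-activated LiBH4 reduces the exocyclic imide carbonyl to the primary alcohol without affecting the alkene, the silyl ether or either stereocentre (the descriptor at C2 changes from S to R only through CIP priorities).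

Step 7
Reactants: 13 (2R,3R)-2-(4-allyl-2,6-dimethoxyphenoxy)-3-(tert-butyldimethylsilyloxy)-3-(3,4,5-trimethoxyphenyl)propan-1-ol
Product: 14 (2R,3R)-2-(4-allyl-2,6-dimethoxyphenoxy)-3-(tert-butyldimethylsilyloxy)-3-(3,4,5-trimethoxyphenyl)propyl acetate
Conditions: Ac2O (1.5 equiv), pyridine, 4-(dimethylamino)pyridine (5 mol %), CH2Cl2, 0 °C to rt
Reagents that add atoms: acetic anhydride, CC(=O)OC(C)=O
Why: Nucleophile-catalysed acylation via the N-acetylpyridinium ion of the only free hydroxyl, which is primary, so the position of the acetate is unambiguous.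

Step 8
Reactants: 14 (2R,3R)-2-(4-allyl-2,6-dimethoxyphenoxy)-3-(tert-butyldimethylsilyloxy)-3-(3,4,5-trimethoxyphenyl)propyl acetate
Product: 15 (2R,3R)-2-(4-allyl-2,6-dimethoxyphenoxy)-3-hydroxy-3-(3,4,5-trimethoxyphenyl)propyl acetate (target, 7R,8R)
Conditions: HF·pyridine, pyridine, THF, 0 °C to rt
Reagents that add atoms: none
Why: Fluoride-mediated desilylation driven by the strong Si–F bond under buffered weakly acidic conditions, which avoid base-induced acetate loss or migration and do not ionise the benzylic position, so (7R,8R) is retained.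

**Compound list**
1 | 4-allyl-2,6-dimethoxyphenol (methoxyeugenol) | C=CCc1cc(OC)c(O)c(OC)c1 | starting material
2 | ethyl bromoacetate | CCOC(=O)CBr | starting material
3 | ethyl 2-(4-allyl-2,6-dimethoxyphenoxy)acetate | C=CCc1cc(OC)c(OCC(=O)OCC)c(OC)c1 | intermediate
4 | 2-(4-allyl-2,6-dimethoxyphenoxy)acetic acid | C=CCc1cc(OC)c(OCC(=O)O)c(OC)c1 | intermediate
5 | (S)-4-benzyloxazolidin-2-one | O=C1N[C@@H](Cc2ccccc2)CO1 | starting material
6 | 2-(4-allyl-2,6-dimethoxyphenoxy)acetic pivalic anhydride | C=CCc1cc(OC)c(OCC(=O)OC(=O)C(C)(C)C)c(OC)c1 | intermediate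
7 | (S)-4-benzyl-3-[2-(4-allyl-2,6-dimethoxyphenoxy)acetyl]oxazolidin-2-one | C=CCc1cc(OC)c(OCC(=O)N2C(=O)OC[C@@H]2Cc2ccccc2)c(OC)c1 | intermediate
8 | 3,4,5-trimethoxybenzaldehyde | COc1cc(C=O)cc(OC)c1OC | starting material
9 | Z-dibutylboron enolate of 7 (O–B and aryloxy cis on the enol double bond) | C=CCc1cc(OC)c(O/C=C(\OB(CCCC)CCCC)N2C(=O)OC[C@@H]2Cc2ccccc2)c(OC)c1 | intermediate
10 | O-dibutylboryl aldolate of 11 (2S,3R) | C=CCc1cc(OC)c(O[C@H](C(=O)N2C(=O)OC[C@@H]2Cc2ccccc2)[C@H](OB(CCCC)CCCC)c2cc(OC)c(OC)c(OC)c2)c(OC)c1 | intermediate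
11 | (S)-4-benzyl-3-[(2S,3R)-2-(4-allyl-2,6-dimethoxyphenoxy)-3-hydroxy-3-(3,4,5-trimethoxyphenyl)propanoyl]oxazolidin-2-one | C=CCc1cc(OC)c(O[C@H](C(=O)N2C(=O)OC[C@@H]2Cc2ccccc2)[C@H](O)c2cc(OC)c(OC)c(OC)c2)c(OC)c1 | intermediate
12 | (S)-4-benzyl-3-[(2S,3R)-2-(4-allyl-2,6-dimethoxyphenoxy)-3-(tert-butyldimethylsilyloxy)-3-(3,4,5-trimethoxyphenyl)propanoyl]oxazolidin-2-one | C=CCc1cc(OC)c(O[C@H](C(=O)N2C(=O)OC[C@@H]2Cc2ccccc2)[C@H](O[Si](C)(C)C(C)(C)C)c2cc(OC)c(OC)c(OC)c2)c(OC)c1 | intermediate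
13 | (2R,3R)-2-(4-allyl-2,6-dimethoxyphenoxy)-3-(tert-butyldimethylsilyloxy)-3-(3,4,5-trimethoxyphenyl)propan-1-ol | C=CCc1cc(OC)c(O[C@H](CO)[C@H](O[Si](C)(C)C(C)(C)C)c2cc(OC)c(OC)c(OC)c2)c(OC)c1 | intermediate
14 | (2R,3R)-2-(4-allyl-2,6-dimethoxyphenoxy)-3-(tert-butyldimethylsilyloxy)-3-(3,4,5-trimethoxyphenyl)propyl acetate | C=CCc1cc(OC)c(O[C@H](COC(C)=O)[C@H](O[Si](C)(C)C(C)(C)C)c2cc(OC)c(OC)c(OC)c2)c(OC)c1 | intermediate
15 | (2R,3R)-2-(4-allyl-2,6-dimethoxyphenoxy)-3-hydroxy-3-(3,4,5-trimethoxyphenyl)propyl acetate | C=CCc1cc(OC)c(O[C@H](COC(C)=O)[C@H](O)c2cc(OC)c(OC)c(OC)c2)c(OC)c1 | target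

**Totals**
Total step count: 8. Longest linear sequence: 8 steps (1 to 15).

**Three steps most likely to fail, with fallbacks**

Step 4 (aldol; risk of incomplete enolisation of the bulky aryloxyacetyl imide or of eroded syn selectivity). The fallback sets out from 3 and comes back at 13. The lithium enolate of 3 (LiN(SiMe3)2, 2.2 equiv, THF, −78 °C) is C-acylated with 3,4,5-trimethoxybenzoyl chloride in a crossed Claisen condensation to give ethyl 2-(4-allyl-2,6-dimethoxyphenoxy)-3-oxo-3-(3,4,5-trimethoxyphenyl)propanoate F1, whose C2 centre is configurationally labile. Asymmetric transfer hydrogenation with dynamic kinetic resolution (RuCl[(S,S)-TsDPEN](p-cymene), HCO2H/Et3N 5:2, CH2Cl2, 30 °C) delivers hydride to the aryl ketone face used for acetophenone to (S)-1-phenylethanol and gives the syn product ethyl (2S,3R)-2-(4-allyl-2,6-dimethoxyphenoxy)-3-hydroxy-3-(3,4,5-trimethoxyphenyl)propanoate F2. Silylation (TBSOTf, 2,6-lutidine, CH2Cl2) gives ethyl (2S,3R)-2-(4-allyl-2,6-dimethoxyphenoxy)-3-(tert-butyldimethylsilyloxy)-3-(3,4,5-trimethoxyphenyl)propanoate F3, and iBu2AlH (CH2Cl2, −78 to 0 °C) reduces the ester to 13.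

Step 6 (reductive auxiliary removal; risk of endocyclic attack on the hindered imide or of silyl migration to the new primary alkoxide). The fallback sets out from 12 and comes back at 13. Transthioesterification with EtSLi (from EtSH and n-BuLi, THF, 0 °C) cleaves only the exocyclic carbonyl and gives S-ethyl (2S,3R)-2-(4-allyl-2,6-dimethoxyphenoxy)-3-(tert-butyldimethylsilyloxy)-3-(3,4,5-trimethoxyphenyl)propanethioate F4. This unhindered thioester is reduced by NaBH4 in EtOH at 0 °C to 13.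

Step 8 (final desilylation; risk of acetate migration or loss, or of benzylic ionisation next to the electron-rich ring). The fallback sets out from 13 and comes back at 15. The silyl group is removed before any ester is present (Bu4NF, THF, 0 °C) to give (1R,2R)-2-(4-allyl-2,6-dimethoxyphenoxy)-1-(3,4,5-trimethoxyphenyl)propane-1,3-diol F5. The primary hydroxyl is then acetylated selectively over the hindered benzylic one with acetyl chloride and 2,4,6-collidine in CH2Cl2 at −78 °C, giving 15 directly.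

**Further compounds**
F1 | step 4 | ethyl 2-(4-allyl-2,6-dimethoxyphenoxy)-3-oxo-3-(3,4,5-trimethoxyphenyl)propanoate | C=CCc1cc(OC)c(OC(C(=O)OCC)C(=O)c2cc(OC)c(OC)c(OC)c2)c(OC)c1
F2 | step 4 | ethyl (2S,3R)-2-(4-allyl-2,6-dimethoxyphenoxy)-3-hydroxy-3-(3,4,5-trimethoxyphenyl)propanoate | C=CCc1cc(OC)c(O[C@H](C(=O)OCC)[C@H](O)c2cc(OC)c(OC)c(OC)c2)c(OC)c1
F3 | step 4 | ethyl (2S,3R)-2-(4-allyl-2,6-dimethoxyphenoxy)-3-(tert-butyldimethylsilyloxy)-3-(3,4,5-trimethoxyphenyl)propanoate | C=CCc1cc(OC)c(O[C@H](C(=O)OCC)[C@H](O[Si](C)(C)C(C)(C)C)c2cc(OC)c(OC)c(OC)c2)c(OC)c1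
F4 | step 6 | S-ethyl (2S,3R)-2-(4-allyl-2,6-dimethoxyphenoxy)-3-(tert-butyldimethylsilyloxy)-3-(3,4,5-trimethoxyphenyl)propanethioate | C=CCc1cc(OC)c(O[C@H](C(=O)SCC)[C@H](O[Si](C)(C)C(C)(C)C)c2cc(OC)c(OC)c(OC)c2)c(OC)c1
F5 | step 8 | (1R,2R)-2-(4-allyl-2,6-dimethoxyphenoxy)-1-(3,4,5-trimethoxyphenyl)propane-1,3-diol | C=CCc1cc(OC)c(O[C@H](CO)[C@H](O)c2cc(OC)c(OC)c(OC)c2)c(OC)c1
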